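**Plan**

- Retrosynthesis: the ester arm is traced back to a silyl-protected hydroxyethyl arm and the C5 methyl to CH2–HgBr. The cuts then follow in this order: the O1–C5 bond of the dioxolane, the C3–OO bond (oxetane perhydrolysis), C5=CH2 (Wittig), the C5–C1' bond to the side chain (Weinreb ketone synthesis) and C3'–C4' of the chain (Li2CuCl4 coupling).
- Forward: the chain is assembled first and its Grignard reagent is added to the mevalonate-derived Weinreb amide. The ketone is methylenated, the 1,3-diol is closed to an oxetane and opened with H2O2. The only ring of the target, the 1,2-dioxolane, closes last by peroxymercuration, followed by demercuration and oxidation of the arm.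
- Enabling feature: C3 of the dioxolane, with its methyl, its oxygen and two CH2 arms, is the carbinol carbon of (R)-mevalonolactone. The C5 methyl is a masked exocyclic methylene whose substituted carbon the C3 hydroperoxide reaches through a five-membered ring.
- Stereochemistry: C3 comes from (R)-mevalonolactone with one inversion in the perhydrolysis. The chain methyl centre comes from (2S)-3-bromo-2-methylpropan-1-ol. C5 is set in the ring closure relative to C3.

Key step: step 11

Assumption: the chain stereocentre is bought as the commercial, Roche-ester-derived bromo alcohol 2, and the C5 preference in step 11 is taken to be modest, so separation and re-equilibration of the C5 epimer are part of the plan.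

**Step 1**
Reactants: 1 (5-bromopentyl)benzene; 2 (2S)-3-bromo-2-methylpropan-1-ol
Product: 4 (2R)-2-methyl-8-phenyloctan-1-ol, via 5-phenylpentylmagnesium bromide 3 (not isolated)
Conditions: 1 (2.6 equiv), Mg, THF, 40 °C; then 2 (1 equiv), Li2CuCl4 (5 mol %), THF, −20 °C → rt; aq NH4Cl
Reagents that add atoms: none
Why: In this Kochi-type Li2CuCl4-catalysed alkyl–alkyl coupling the first equivalent of 3 turns the hydroxyl of 2 into an inert magnesium alkoxide and the next displaces the primary bromide, so the methyl-bearing centre next to the reacting CH2 is not touched.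

**Step 2**
Reactants: 4 (2R)-2-methyl-8-phenyloctan-1-ol
Product: 5 [(7R)-8-bromo-7-methyloctyl]benzene
Conditions: CBr4, PPh3, CH2Cl2, 0 °C → rt
Reagents that add atoms: tetrabromomethane BrC(Br)(Br)Br
Why: The Appel bromination displaces the activated primary oxygen by SN2 at the CH2 carbon, so the neighbouring stereocentre is not involved.

**Step 3**
Reactants: 6 (R)-mevalonolactone
Product: 7 (3R)-3,5-dihydroxy-N-methoxy-N,3-dimethylpentanamide
Conditions: MeNH(OMe)·HCl, i-PrMgCl, THF, −20 °C → 0 °C; aq NH4Cl
Reagents that add atoms: N,O-dimethylhydroxylamine hydrochloride CNOC.Cl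
Why: Weinreb aminolysis of the lactone by the chloromagnesium amide opens the ring at the acyl carbon and leaves the tertiary carbinol centre as it is.

**Step 4**
Reactants: 7 (3R)-3,5-dihydroxy-N-methoxy-N,3-dimethylpentanamide
Product: 8 (3R)-N-methoxy-N,3-dimethyl-3,5-bis(triethylsilyloxy)pentanamide
Conditions: TESOTf (2.5 equiv), 2,6-lutidine, CH2Cl2, −78 °C → 0 °C
Reagents that add atoms: triethylsilyl trifluoromethanesulfonate CC[Si](CC)(CC)OS(=O)(=O)C(F)(F)F
Why: Silyl triflate silylation caps the primary and the hindered tertiary hydroxyl alike, which blocks relactonisation and keeps both from consuming the Grignard reagent in the next step.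

**Step 5**
Reactants: 8 (3R)-N-methoxy-N,3-dimethyl-3,5-bis(triethylsilyloxy)pentanamide; 5 [(7R)-8-bromo-7-methyloctyl]benzene
Product: 10 (3R,7R)-3,7-dimethyl-13-phenyl-1,3-bis(triethylsilyloxy)tridecan-5-one, via (2R)-2-methyl-8-phenyloctylmagnesium bromide 9 (not isolated)
Conditions: 5 (1.3 equiv), Mg, THF, rt → 40 °C; then 8, THF, 0 °C → rt; aq NH4Cl
Reagents that add atoms: none
Why: In this Weinreb ketone synthesis the chelated tetrahedral magnesium adduct survives until work-up, so a single addition of 9 forms the bond between the future C5 and the side chain and stops at the ketone.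

**Step 6**
Reactants: 10 (3R,7R)-3,7-dimethyl-13-phenyl-1,3-bis(triethylsilyloxy)tridecan-5-one
Product: 11 (3S,7R)-3,7-dimethyl-5-methylidene-13-phenyl-1,3-bis(triethylsilyloxy)tridecane
Conditions: Ph3PCH3Br, KOt-Bu, THF, 0 °C → rt
Reagents that add atoms: methyltriphenylphosphonium bromide C[P+](c1ccccc1)(c1ccccc1)c1ccccc1.[Br-]
Why: Wittig methylenation with the unstabilised ylide turns the ketone carbon into the exocyclic methylene that later becomes C5 with its methyl, and the ketone has no α-stereocentre that could be lost.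

**Step 7**
Reactants: 11 (3S,7R)-3,7-dimethyl-5-methylidene-13-phenyl-1,3-bis(triethylsilyloxy)tridecane
Product: 12 (3S,7R)-3,7-dimethyl-5-methylidene-13-phenyltridecane-1,3-diol
Conditions: TBAF (3 equiv), THF, 0 °C → rt
Reagents that add atoms: none
Why: Fluoride-induced desilylation removes both triethylsilyl ethers without affecting the alkene or the configuration of the tertiary carbinol.

**Step 8**
Reactants: 12 (3S,7R)-3,7-dimethyl-5-methylidene-13-phenyltridecane-1,3-diol
Product: 14 (2S)-2-methyl-2-[(4R)-4-methyl-2-methylidene-10-phenyldecyl]oxetane, via primary monotosylate 13 (not isolated)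
Conditions: n-BuLi (1.0 equiv), THF, 0 °C; TsCl (1.0 equiv), 0 °C; then n-BuLi (1.05 equiv), 0 °C → 60 °C
Reagents that add atoms: none
Why: One-pot tosylation of the primary hydroxyl and intramolecular Williamson etherification (4-exo-tet) by the tertiary lithium alkoxide closes the oxetane with retention at C3, because the tertiary C–O bond is never broken.

**Step 9**
Reactants: 14 (2S)-2-methyl-2-[(4R)-4-methyl-2-methylidene-10-phenyldecyl]oxetane; 15 hydrogen peroxide (dried solution in Et2O)
Product: 16 (3R,7R)-3-hydroperoxy-3,7-dimethyl-5-methylidene-13-phenyltridecan-1-ol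
Conditions: 15 (10 equiv), TMSOTf (0.3 equiv), Et2O, −78 °C → −20 °C; aq NaHCO3
Reagents that add atoms: none
Why: In this Lewis-acid-promoted perhydrolysis of a 2,2-disubstituted oxetane, H2O2 attacks the more substituted carbon of the activated oxonium from the rear in a borderline SN2 event, so the C3 hydroperoxide should form with inversion to the required configuration while the low temperature keeps the homoallylic alkene out of play.

**Step 10**
Reactants: 16 (3R,7R)-3-hydroperoxy-3,7-dimethyl-5-methylidene-13-phenyltridecan-1-ol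
Product: 18 tert-butyl{[(3R,7R)-3-hydroperoxy-3,7-dimethyl-5-methylidene-13-phenyltridecyl]oxy}dimethylsilane, via bis-TBS derivative 17 (not isolated)
Conditions: TBSCl (2.4 equiv), imidazole, DMF, 0 °C → rt; then K2CO3 (0.3 equiv), MeOH, 0 °C → rt
Reagents that add atoms: tert-butyldimethylsilyl chloride CC(C)(C)[Si](C)(C)Cl
Why: Silylation of both O–H groups is followed by base-catalysed methanolysis, which should cleave only the Si–OO bond because the peroxide anion leaves silicon far more readily than a primary alkoxide, so the free hydroperoxide returns with the arm protected.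

**Step 11**
Reactants: 18 tert-butyl{[(3R,7R)-3-hydroperoxy-3,7-dimethyl-5-methylidene-13-phenyltridecyl]oxy}dimethylsilane
Product: 20 tert-butyl(2-{(3S,5S)-5-[(bromomercurio)methyl]-3-methyl-5-[(2R)-2-methyl-8-phenyloctyl]-1,2-dioxolan-3-yl}ethoxy)dimethylsilane, via acetoxymercurial 19 (not isolated)
Conditions: Hg(OAc)2 (1.2 equiv), HClO4 (70% aq, 2 mol %), CH2Cl2, 0 °C → rt; then aq KBr
Reagents that add atoms: mercury diacetate CC(=O)O[Hg]OC(C)=O; potassium bromide [K+].[Br-]
Why: Hg(OAc)2, made more electrophilic by a trace of HClO4, forms a mercurinium ion on the 1,1-disubstituted C5=CH2 bond, and the tertiary C3 hydroperoxide opens it at the fully substituted carbon to give acetoxymercurial 19, which bromide exchange converts into the chromatographable bromide 20. The closest known reaction type is the cycloperoxymercuration of alkenyl hydroperoxides to 1,2-dioxolanes. The 1,2-dioxolane closes in the 5-exo-trig mode through the new O–C5 bond. C5 is set relative to the fixed C3 centre: the addition is reversible under the acidic conditions, so the mixture should drift toward the isomer with the β-branched chain trans to the silyloxyethyl arm and cis only to the C3 methyl, but this bias is expected to be modest and the other C5 epimer is to be separated and returned to the same conditions. The step also needs Markovnikov regioselectivity, which the better-stabilised tertiary end of the mercurinium ion provides, and chemoselectivity for the hydroperoxide, which the silyl ether secures by keeping the arm oxygen out of a 6-exo closure while the absence of a free carbocation suppresses Hock cleavage.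

**Step 12**
Reactants: 20 tert-butyl(2-{(3S,5S)-5-[(bromomercurio)methyl]-3-methyl-5-[(2R)-2-methyl-8-phenyloctyl]-1,2-dioxolan-3-yl}ethoxy)dimethylsilane
Product: 21 tert-butyl(2-{(3S,5S)-3,5-dimethyl-5-[(2R)-2-methyl-8-phenyloctyl]-1,2-dioxolan-3-yl}ethoxy)dimethylsilane
Conditions: NaBH4, 2 M aq NaOH, CH2Cl2, 0 °C
Reagents that add atoms: none
Why: Hydridodemercuration through the alkylmercury hydride and a radical chain replaces C–Hg by C–H at the exocyclic CH2, so neither ring stereocentre is touched, and the cold concentrated hydride is meant to trap the primary radical before it attacks the O–O bond.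

**Step 13**
Reactants: 21 tert-butyl(2-{(3S,5S)-3,5-dimethyl-5-[(2R)-2-methyl-8-phenyloctyl]-1,2-dioxolan-3-yl}ethoxy)dimethylsilane
Product: 22 2-{(3S,5S)-3,5-dimethyl-5-[(2R)-2-methyl-8-phenyloctyl]-1,2-dioxolan-3-yl}ethan-1-ol
Conditions: TBAF, AcOH, THF, 0 °C → rt
Reagents that add atoms: none
Why: Buffered fluoride desilylation frees the primary alcohol under conditions that a dialkyl peroxide tolerates.

**Step 14**
Reactants: 22 2-{(3S,5S)-3,5-dimethyl-5-[(2R)-2-methyl-8-phenyloctyl]-1,2-dioxolan-3-yl}ethan-1-ol
Product: 23 {(3R,5S)-3,5-dimethyl-5-[(2R)-2-methyl-8-phenyloctyl]-1,2-dioxolan-3-yl}acetic acid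
Conditions: TEMPO (0.2 equiv), PhI(OAc)2 (2.5 equiv), MeCN/H2O 1:1, rt
Reagents that add atoms: water O
Why: The TEMPO/PhI(OAc)2 oxidation takes the primary alcohol through the aldehyde hydrate to the acid under near-neutral conditions that should spare the peroxide and the benzylic CH2 and avoid base-induced opening of the β-peroxy carbonyl unit.

**Step 15**
Reactants: 23 {(3R,5S)-3,5-dimethyl-5-[(2R)-2-methyl-8-phenyloctyl]-1,2-dioxolan-3-yl}acetic acid
Product: 24 methyl {(3R,5S)-3,5-dimethyl-5-[(2R)-2-methyl-8-phenyloctyl]-1,2-dioxolan-3-yl}acetate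
Conditions: TMSCHN2, MeOH/toluene 1:4, 0 °C → rt
Reagents that add atoms: trimethylsilyldiazomethane C[Si](C)(C)C=[N+]=[N-]
Why: Methyl esterification with trimethylsilyldiazomethane in methanol runs under neutral conditions, so the base-sensitive β-peroxy ester forms without ring opening.

Note on descriptors: the spatial arrangement at the mevalonate carbon changes only in step 9. The R/S changes at 10→11, 18→20 and 22→23, and at the chain centre at 2→4, are switches of CIP priority.

**Compound list**

1 | (5-bromopentyl)benzene | BrCCCCCc1ccccc1 | starting material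
2 | (2S)-3-bromo-2-methylpropan-1-ol | OC[C@H](C)CBr | starting material
3 | 5-phenylpentylmagnesium bromide | Br[Mg]CCCCCc1ccccc1 | intermediate
4 | (2R)-2-methyl-8-phenyloctan-1-ol | OC[C@H](C)CCCCCCc1ccccc1 | intermediate
5 | [(7R)-8-bromo-7-methyloctyl]benzene | BrC[C@H](C)CCCCCCc1ccccc1 | intermediate
6 | (R)-mevalonolactone | C[C@@]1(O)CCOC(=O)C1 | starting material
7 | (3R)-3,5-dihydroxy-N-methoxy-N,3-dimethylpentanamide | CON(C)C(=O)C[C@](C)(O)CCO | intermediate
8 | (3R)-N-methoxy-N,3-dimethyl-3,5-bis(triethylsilyloxy)pentanamide | CON(C)C(=O)C[C@](C)(O[Si](CC)(CC)CC)CCO[Si](CC)(CC)CC | intermediate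
9 | (2R)-2-methyl-8-phenyloctylmagnesium bromide | Br[Mg]C[C@H](C)CCCCCCc1ccccc1 | intermediate
10 | (3R,7R)-3,7-dimethyl-13-phenyl-1,3-bis(triethylsilyloxy)tridecan-5-one | CC[Si](CC)(CC)OCC[C@@](C)(O[Si](CC)(CC)CC)CC(=O)C[C@H](C)CCCCCCc1ccccc1 | intermediate
11 | (3S,7R)-3,7-dimethyl-5-methylidene-13-phenyl-1,3-bis(triethylsilyloxy)tridecane | CC[Si](CC)(CC)OCC[C@@](C)(O[Si](CC)(CC)CC)CC(=C)C[C@H](C)CCCCCCc1ccccc1 | intermediate
12 | (3S,7R)-3,7-dimethyl-5-methylidene-13-phenyltridecane-1,3-diol | OCC[C@@](C)(O)CC(=C)C[C@H](C)CCCCCCc1ccccc1 | intermediate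
13 | (3S,7R)-3-hydroxy-3,7-dimethyl-5-methylidene-13-phenyltridecyl 4-methylbenzenesulfonate | Cc1ccc(cc1)S(=O)(=O)OCC[C@@](C)(O)CC(=C)C[C@H](C)CCCCCCc1ccccc1 | intermediate
14 | (2S)-2-methyl-2-[(4R)-4-methyl-2-methylidene-10-phenyldecyl]oxetane | C1C[C@@](C)(O1)CC(=C)C[C@H](C)CCCCCCc2ccccc2 | intermediate
15 | hydrogen peroxide | OO | starting material
16 | (3R,7R)-3-hydroperoxy-3,7-dimethyl-5-methylidene-13-phenyltridecan-1-ol | OCC[C@](C)(OO)CC(=C)C[C@H](C)CCCCCCc1ccccc1 | intermediate
17 | tert-butyl({(3R,7R)-3-[(tert-butyldimethylsilyl)peroxy]-3,7-dimethyl-5-methylidene-13-phenyltridecyl}oxy)dimethylsilane | CC(C)(C)[Si](C)(C)OCC[C@](C)(OO[Si](C)(C)C(C)(C)C)CC(=C)C[C@H](C)CCCCCCc1ccccc1 | intermediate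
18 | tert-butyl{[(3R,7R)-3-hydroperoxy-3,7-dimethyl-5-methylidene-13-phenyltridecyl]oxy}dimethylsilane | CC(C)(C)[Si](C)(C)OCC[C@](C)(OO)CC(=C)C[C@H](C)CCCCCCc1ccccc1 | intermediate
19 | tert-butyl(2-{(3S,5S)-5-[(acetoxymercurio)methyl]-3-methyl-5-[(2R)-2-methyl-8-phenyloctyl]-1,2-dioxolan-3-yl}ethoxy)dimethylsilane | CC(C)(C)[Si](C)(C)OCC[C@@]1(C)C[C@](C[Hg]OC(C)=O)(C[C@H](C)CCCCCCc2ccccc2)OO1 | intermediate
20 | tert-butyl(2-{(3S,5S)-5-[(bromomercurio)methyl]-3-methyl-5-[(2R)-2-methyl-8-phenyloctyl]-1,2-dioxolan-3-yl}ethoxy)dimethylsilane | CC(C)(C)[Si](C)(C)OCC[C@@]1(C)C[C@](C[Hg]Br)(C[C@H](C)CCCCCCc2ccccc2)OO1 | intermediate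
21 | tert-butyl(2-{(3S,5S)-3,5-dimethyl-5-[(2R)-2-methyl-8-phenyloctyl]-1,2-dioxolan-3-yl}ethoxy)dimethylsilane | CC(C)(C)[Si](C)(C)OCC[C@@]1(C)C[C@](C)(C[C@H](C)CCCCCCc2ccccc2)OO1 | intermediate
22 | 2-{(3S,5S)-3,5-dimethyl-5-[(2R)-2-methyl-8-phenyloctyl]-1,2-dioxolan-3-yl}ethan-1-ol | OCC[C@@]1(C)C[C@](C)(C[C@H](C)CCCCCCc2ccccc2)OO1 | intermediate
23 | {(3R,5S)-3,5-dimethyl-5-[(2R)-2-methyl-8-phenyloctyl]-1,2-dioxolan-3-yl}acetic acid | OC(=O)C[C@@]1(C)C[C@](C)(C[C@H](C)CCCCCCc2ccccc2)OO1 | intermediate
24 | methyl {(3R,5S)-3,5-dimethyl-5-[(2R)-2-methyl-8-phenyloctyl]-1,2-dioxolan-3-yl}acetate | COC(=O)C[C@@]1(C)C[C@](C)(C[C@H](C)CCCCCCc2ccccc2)OO1 | target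

**Step count and risks**

Total step count: 15. Longest linear sequence: 13 steps (steps 3 to 15, from 6).

Steps most likely to fail:

1. Step 11. The facial discrimination at C5 may be too weak, and the long acidic equilibration may slowly erode the silyl ether or the hydroperoxide. Fallback: from 18 the ring is closed under kinetic halonium control instead (N-iodosuccinimide, CH2Cl2, 0 °C), a peroxy-iodocyclisation that is again 5-exo through the O–C5 bond. It gives tert-butyl(2-{(3S,5S)-5-(iodomethyl)-3-methyl-5-[(2R)-2-methyl-8-phenyloctyl]-1,2-dioxolan-3-yl}ethoxy)dimethylsilane F1, whose C5 epimer is removed by chromatography. Reduction of F1 with Bu3SnH at high concentration (Et3B/air, 0 °C) rejoins the route at 21.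

2. Step 9. The activated oxetane may partly ionise to a free tertiary cation, which would erode the configuration at C3 and open elimination pathways. Fallback: from 14 the order of the two C–O bond formations is reversed. Mukaiyama–Isayama hydroperoxysilylation of the methylidene group (Co(acac)2 cat., O2, Et3SiH, EtOH) gives triethyl({(4R)-2,4-dimethyl-1-[(2R)-2-methyloxetan-2-yl]-10-phenyldecan-2-yl}peroxy)silane F2 as both C2 epimers. Mild methanolysis (K2CO3, MeOH) frees (2R)-2-[(4R)-2-hydroperoxy-2,4-dimethyl-10-phenyldecyl]-2-methyloxetane F3. With catalytic TMSOTf in CH2Cl2 at −78 °C the tethered hydroperoxide should open the oxetane at its quaternary carbon, 5-exo-tet with inversion. After separation of the C5 epimer the product is 22, so this path bypasses steps 9 to 13.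

3. Step 10. Silylation and methanolysis may not discriminate cleanly between the alcohol and hydroperoxide oxygens, or the silyl peroxide may rearrange instead of being cleaved. Fallback: from 16 no protecting group is used. Hg(OAc)2 in CH2Cl2 at 0 °C without added strong acid, then aq KBr, should give 2-{(3S,5S)-5-[(bromomercurio)methyl]-3-methyl-5-[(2R)-2-methyl-8-phenyloctyl]-1,2-dioxolan-3-yl}ethan-1-ol F4; under these kinetic conditions the hydroperoxide, the better nucleophile closing the smaller ring, should outrun 6-exo attack by the hydroxyl. NaBH4/aq NaOH demercuration of F4 then delivers 22 directly.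

**Further compounds**

F1 | step 11 | tert-butyl(2-{(3S,5S)-5-(iodomethyl)-3-methyl-5-[(2R)-2-methyl-8-phenyloctyl]-1,2-dioxolan-3-yl}ethoxy)dimethylsilane | CC(C)(C)[Si](C)(C)OCC[C@@]1(C)C[C@](CI)(C[C@H](C)CCCCCCc2ccccc2)OO1
F2 | step 9 | triethyl({(4R)-2,4-dimethyl-1-[(2R)-2-methyloxetan-2-yl]-10-phenyldecan-2-yl}peroxy)silane, both C2 epimers | C1C[C@@](C)(O1)CC(C)(OO[Si](CC)(CC)CC)C[C@H](C)CCCCCCc2ccccc2
F3 | step 9 | (2R)-2-[(4R)-2-hydroperoxy-2,4-dimethyl-10-phenyldecyl]-2-methyloxetane, both C2 epimers | C1C[C@@](C)(O1)CC(C)(OO)C[C@H](C)CCCCCCc2ccccc2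
F4 | step 10 | 2-{(3S,5S)-5-[(bromomercurio)methyl]-3-methyl-5-[(2R)-2-methyl-8-phenyloctyl]-1,2-dioxolan-3-yl}ethan-1-ol | OCC[C@@]1(C)C[C@](C[Hg]Br)(C[C@H](C)CCCCCCc2ccccc2)OO1
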